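**Retrosynthetic overview**

1. The target is two (3R,4S)-3,4,5-trimethyl benzopyran halves joined C7–CH2–C7′. The bridge is cut last: an ortho-quinone methide released from a 7-(dimethylaminomethyl) lactone half is attacked by C7′ of the quinone methide half, a vinylogous acid. Both halves, and so all four stereocentres, come from one lactone, (3R,4S)-6,8-dihydroxy-3,4,5-trimethylisochroman-1-one.
2. The lactone ring is cut at C8a–C1 and C3–C4 (and at the ester bond C1–O2). This leaves a flat, achiral aryl O-carbamate and acetaldehyde; one lithiation sequence makes both C–C bonds, both stereocentres and the ring.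
3. Enabling feature: C8a lies between C8, which carries the phenol oxygen, and C4a, which carries the benzylic carbon C4. C1 can therefore be parked on O8 as a diethylcarbamate, moved to C8a by a 1,3 O→C shift that frees the C8 phenol, and then used as the amide that acidifies C4–H and finally as the acyl donor for O2.
4. Ring order: benzene ring bought (substituents by Kumada coupling, C–H borylation/oxidation and directed metalation) → lactone ring (key step) → pyran ring of the quinone methide half from the same lactone (lactol, dehydration) → methylene bridge.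

Key step: step 5

Remark: both enantiomers of sparteine are commercially available, and step 5 uses whichever delivers the (4S) configuration.
Remark: the quinone methide half is written throughout as the 6-hydroxy-8-oxo tautomer of the target SMILES, which equilibrates rapidly with the 8-hydroxy-6-oxo form.
Remark: the isochroman locants of the lactone (C1, O2, C3, C4, C4a, C5 to C8, C8a) are used for all of its precursors.

**Route**

Step 1
Reactants: 1 1-bromo-3-methoxy-2-methylbenzene
Product: 2 1-ethyl-3-methoxy-2-methylbenzene
Conditions: EtMgBr (1.5 equiv), NiCl2(dppp) (2 mol%), Et2O, 0 °C → reflux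
Reagents that add atoms: ethylmagnesium bromide, CC[Mg]Br
Why: Kumada–Corriu coupling, in which NiCl2(dppp) couples primary alkyl Grignard reagents with ortho-substituted aryl bromides faster than β-hydride elimination can intervene, and the methyl ether is inert.

Step 2
Reactants: 2 1-ethyl-3-methoxy-2-methylbenzene
Product: 4 3-ethyl-5-methoxy-4-methylphenol, via aryl boronate 3 (not isolated)
Conditions: B2pin2 (1.0 equiv), [Ir(OMe)(cod)]2 (1.5 mol%), dtbpy (3 mol%), THF, 80 °C; then 30% H2O2, aq. NaOH, 0 °C → rt
Reagents that add atoms: bis(pinacolato)diboron, CC1(C)OB(OC1(C)C)B1OC(C)(C)C(C)(C)O1 (boron of intermediate 3 only); hydrogen peroxide, OO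
Why: Iridium-catalysed C–H borylation is governed by sterics, so a 1,2,3-trisubstituted benzene should react at C5, the only C–H without an ortho substituent, and the boronate is oxidised in the same flask at the same position (C–H borylation/oxidation).

Step 3
Reactants: 4 3-ethyl-5-methoxy-4-methylphenol
Product: 5 3-ethyl-5-methoxy-4-methylphenyl N,N-diethylcarbamate
Conditions: NaH, THF, 0 °C; ClC(O)NEt2, 0 °C → rt
Reagents that add atoms: N,N-diethylcarbamoyl chloride, CCN(CC)C(=O)Cl
Why: O-Acylation of the sodium phenoxide with a carbamoyl chloride (carbamate formation) installs the group that will later direct metalation and deliver C1.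

Step 4
Reactants: 5 3-ethyl-5-methoxy-4-methylphenyl N,N-diethylcarbamate
Product: 7 5-ethyl-3-methoxy-4-methyl-2-(trimethylsilyl)phenyl N,N-diethylcarbamate, via aryllithium 6 (not isolated)
Conditions: s-BuLi (1.1 equiv), TMEDA, THF, −78 °C, 1 h; TMSCl, −78 °C → rt
Reagents that add atoms: chlorotrimethylsilane, C[Si](C)(C)Cl; sec-butyllithium, CCC(C)[Li] (lithium of intermediate 6 only)
Why: Directed ortho metalation, in which the C–H between the carbamate and the methoxy group (future C7) is the most acidic, and trapping at −78 °C, below the temperature of the Fries shift, puts a removable silyl block there so that the next lithiation can only occur at the future C8a.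

Step 5
Reactants: 7 5-ethyl-3-methoxy-4-methyl-2-(trimethylsilyl)phenyl N,N-diethylcarbamate
Product: 12 (3R,4S)-8-hydroxy-6-methoxy-3,4,5-trimethylisochroman-1-one, via ortho-lithiated carbamate 8 (not isolated), via Fries phenolate 9 (not isolated), via benzylic dilithio species 10 (not isolated), via hydroxy amide 11 (not isolated)
Conditions: s-BuLi/sparteine (1.2 equiv, diamine of the handedness that gives the (4S) lactone), Et2O, −78 °C; → 0 °C; → −78 °C, s-BuLi/sparteine (2.5 equiv, same enantiomer); MeCHO (3 equiv), −78 °C; 1 M HCl; then TsOH·H2O, PhMe, 80 °C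
Reagents that add atoms: acetaldehyde, CC=O; sec-butyllithium, CCC(C)[Li] (lithium of intermediates 8 to 10 only)
Why: Proposed new method: s-BuLi/sparteine removes the C8a proton of 7 (the only C–H ortho to the carbamate, C7 being silylated), and on warming aryllithium 8 attacks its own carbamate carbonyl (anionic ortho-Fries rearrangement, 1,3 O→C shift) to form C8a–C1 and free the C8 phenolate in 9; the amide now at C8a directs a second, lateral lithiation to the adjacent ethyl CH2 (10), whose addition to acetaldehyde forms C3–C4, and acid then closes the lactone by 6-exo-trig attack of the C3 hydroxyl on C1 with loss of diethylamine and removes the silyl block by ipso-protonation. The closest known reaction types are the anionic ortho-Fries rearrangement of silicon-blocked aryl O-carbamates, the sparteine-mediated asymmetric lateral lithiation–substitution of ortho-ethyl tertiary benzamides, and the addition of laterally lithiated ortho-alkylbenzoic acid derivatives to aldehydes followed by lactonisation to 3,4-disubstituted isochromanones; what is new is their use as one uninterrupted sequence on a phenolate-bearing dianion with stereocontrol at both carbons. C4 should be set by the sparteine ligand on lithium, which differentiates the two rapidly interconverting configurations of the benzylic organolithium (dynamic resolution), and C3 by a lithium-bridged addition in which the aldehyde oxygen sits near the amide-bound lithium and the aldehyde methyl group turns away from the C4 methyl group, which leads to the threo adduct and thus to the 3,4-trans lactone. The step needs site selectivity in both deprotonations and face selectivity in the addition: the silyl group at C7 secures the first site, the fact that only the ethyl CH2 is ortho to the amide (the C5 methyl is ortho only to the weakly directing methoxy group) secures the second, and the chiral diamine is the only control element for the faces, so the cis lactone and the minor enantiomer are to be removed by chromatography and crystallisation.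

Step 6
Reactants: 12 (3R,4S)-8-hydroxy-6-methoxy-3,4,5-trimethylisochroman-1-one
Product: 13 (3R,4S)-6,8-dihydroxy-3,4,5-trimethylisochroman-1-one
Conditions: BBr3 (3 equiv), CH2Cl2, −78 → 0 °C; H2O
Reagents that add atoms: none
Why: Lewis-acid cleavage of the aryl methyl ether (BBr3 demethylation) leaves the lactone, which is deactivated by the hydrogen-bonded C8 phenol, and both stereocentres untouched.

Step 7
Reactants: 13 (3R,4S)-6,8-dihydroxy-3,4,5-trimethylisochroman-1-one
Product: 15 (3R,4S)-6-hydroxy-3,4,5-trimethyl-3,4-dihydro-8H-isochromen-8-one (decarboxycitrinin), via lactol 14 (not isolated)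
Conditions: i-Bu2AlH (3.5 equiv), CH2Cl2, −78 °C; 1 M HCl, 0 °C → rt
Reagents that add atoms: none
Why: Partial reduction of the lactone (i-Bu2AlH, tetrahedral aluminium lactolate persistent at −78 °C) gives lactol 14, which on acidification should lose water through the push of the C6 and C8 hydroxyls to give the quinone methide, the stereocentres at C3 and C4 not being involved.

Step 8
Reactants: 13 (3R,4S)-6,8-dihydroxy-3,4,5-trimethylisochroman-1-one
Product: 16 (3R,4S)-7-[(dimethylamino)methyl]-6,8-dihydroxy-3,4,5-trimethylisochroman-1-one
Conditions: CH2=NMe2+ I− (1.1 equiv), Et3N, CH2Cl2, 0 °C → rt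
Reagents that add atoms: N,N-dimethylmethyleneiminium iodide, C=[N+](C)C.[I-]
Why: Mannich reaction (electrophilic aminomethylation with the preformed iminium salt) can only occur at C7, the single unsubstituted ring carbon, which is ortho to both phenols.

Step 9
Reactants: 16 (3R,4S)-7-[(dimethylamino)methyl]-6,8-dihydroxy-3,4,5-trimethylisochroman-1-one; 15 (3R,4S)-6-hydroxy-3,4,5-trimethyl-3,4-dihydro-8H-isochromen-8-one (1.2 equiv)
Product: 18 dicitrinone G, via ortho-quinone methide 17 (not isolated)
Conditions: MeCN, 70 °C, Ar
Reagents that add atoms: none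
Why: Thermal loss of dimethylamine from the ortho-hydroxybenzylamine gives ortho-quinone methide 17, to which the vinylogous acid 15 should add through C7′, its only nucleophilic carbon (Michael addition, rearomatisation of the lactone half), with no stereocentre touched.

**Compound list**

1 | 1-bromo-3-methoxy-2-methylbenzene | COc1cccc(Br)c1C | starting material
2 | 1-ethyl-3-methoxy-2-methylbenzene | CCc1cccc(OC)c1C | intermediate
3 | 2-(3-ethyl-5-methoxy-4-methylphenyl)-4,4,5,5-tetramethyl-1,3,2-dioxaborolane | CCc1cc(B2OC(C)(C)C(C)(C)O2)cc(OC)c1C | intermediate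
4 | 3-ethyl-5-methoxy-4-methylphenol | CCc1cc(O)cc(OC)c1C | intermediate
5 | 3-ethyl-5-methoxy-4-methylphenyl N,N-diethylcarbamate | CCN(CC)C(=O)Oc1cc(CC)c(C)c(OC)c1 | intermediate
6 | [6-(diethylcarbamoyloxy)-4-ethyl-2-methoxy-3-methylphenyl]lithium | CCN(CC)C(=O)Oc1cc(CC)c(C)c(OC)c1[Li] | intermediate
7 | 5-ethyl-3-methoxy-4-methyl-2-(trimethylsilyl)phenyl N,N-diethylcarbamate | CCN(CC)C(=O)Oc1cc(CC)c(C)c(OC)c1[Si](C)(C)C | intermediate
8 | [2-(diethylcarbamoyloxy)-6-ethyl-4-methoxy-5-methyl-3-(trimethylsilyl)phenyl]lithium | CCN(CC)C(=O)Oc1c([Li])c(CC)c(C)c(OC)c1[Si](C)(C)C | intermediate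
9 | lithium 2-(diethylcarbamoyl)-3-ethyl-5-methoxy-4-methyl-6-(trimethylsilyl)phenolate | CCN(CC)C(=O)c1c(O[Li])c([Si](C)(C)C)c(OC)c(C)c1CC | intermediate
10 | lithium 2-(diethylcarbamoyl)-3-(1-lithioethyl)-5-methoxy-4-methyl-6-(trimethylsilyl)phenolate (sparteine complex) | CCN(CC)C(=O)c1c(O[Li])c([Si](C)(C)C)c(OC)c(C)c1C(C)[Li] | intermediate
11 | N,N-diethyl-2-hydroxy-6-[(2S,3R)-3-hydroxybutan-2-yl]-4-methoxy-5-methyl-3-(trimethylsilyl)benzamide | CCN(CC)C(=O)c1c(O)c([Si](C)(C)C)c(OC)c(C)c1[C@H](C)[C@@H](C)O | intermediate
12 | (3R,4S)-8-hydroxy-6-methoxy-3,4,5-trimethylisochroman-1-one | c1c(OC)c(C)c2c(c1O)C(=O)O[C@H](C)[C@H]2C | intermediate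
13 | (3R,4S)-6,8-dihydroxy-3,4,5-trimethylisochroman-1-one | c1c(O)c(C)c2c(c1O)C(=O)O[C@H](C)[C@H]2C | intermediate
14 | (3R,4S)-3,4,5-trimethylisochromane-1,6,8-triol (lactol, both C1 epimers) | c1c(O)c(C)c2c(c1O)C(O)O[C@H](C)[C@H]2C | intermediate
15 | (3R,4S)-6-hydroxy-3,4,5-trimethyl-3,4-dihydro-8H-isochromen-8-one (decarboxycitrinin) | CC1=C2C(=CO[C@H](C)[C@H]2C)C(=O)C=C1O | intermediate
16 | (3R,4S)-7-[(dimethylamino)methyl]-6,8-dihydroxy-3,4,5-trimethylisochroman-1-one | CN(C)Cc1c(O)c(C)c2c(c1O)C(=O)O[C@H](C)[C@H]2C | intermediate
17 | (3R,4S)-8-hydroxy-3,4,5-trimethyl-7-methylidene-3,4-dihydro-1H-isochromene-1,6(7H)-dione | C=C1C(=O)C(C)=C2C(=C1O)C(=O)O[C@H](C)[C@H]2C | intermediate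
18 | dicitrinone G | CC1=C2C(=CO[C@H](C)[C@H]2C)C(=O)C(Cc2c(O)c(C)c3c(c2O)C(=O)O[C@H](C)[C@H]3C)=C1O | target

**Step count**

Total: 9 steps. Longest linear sequence: 8 steps (steps 1 to 6, then step 7 or step 8, then step 9).

**Steps most likely to fail**

Step 5 (Proposed new method). The risk is insufficient control of the two faces when the sparteine-bound benzylic lithium adds to acetaldehyde, or incomplete lateral deprotonation next to the phenolate. The fallback sets out from 7 and returns at 13, using only known operations, with stereocontrol moved from the addition to a reduction.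
- The anionic ortho-Fries rearrangement alone (s-BuLi, TMEDA, THF, −78 °C → rt) would give N,N-diethyl-6-ethyl-2-hydroxy-4-methoxy-5-methyl-3-(trimethylsilyl)benzamide F1.
- O-Methylation (MeI, K2CO3, acetone) would give N,N-diethyl-6-ethyl-2,4-dimethoxy-5-methyl-3-(trimethylsilyl)benzamide F2, an ordinary substrate for amide-directed lateral lithiation.
- s-BuLi/TMEDA at −78 °C followed by N-methoxy-N-methylacetamide would give the racemic ketone N,N-diethyl-2,4-dimethoxy-5-methyl-6-(3-oxobutan-2-yl)-3-(trimethylsilyl)benzamide F3.
- Noyori–Ikariya transfer hydrogenation under dynamic kinetic resolution (RuCl(p-cymene)[(S,S)-TsDPEN] or its antipode, whichever gives the (3R) carbinol; HCO2H/Et3N, DBU) would equilibrate C4 through the enol and set C3, to give N,N-diethyl-6-[(2S,3R)-3-hydroxybutan-2-yl]-2,4-dimethoxy-5-methyl-3-(trimethylsilyl)benzamide F4.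
- TsOH in toluene at 80 °C would lactonise and desilylate to (3R,4S)-6,8-dimethoxy-3,4,5-trimethylisochroman-1-one F5, and excess BBr3 would cleave both ethers to give 13.

Step 7. The risk is ionisation of the aluminium lactolate to the quinone methide while hydride is still present, followed by 1,6-reduction to the isochroman. The fallback sets out from 13 and returns at 15. Aqueous KOH at 150 °C (sealed), then acid, would open the lactone and decarboxylate the 2,4-dihydroxybenzoic acid to (2R,3S)-3-(3,5-dihydroxy-2-methylphenyl)butan-2-ol F6. HC(OEt)3 followed by aqueous HCl would then let the secondary alcohol take up the orthoformate carbon and deliver it to C8a (tethered Friedel–Crafts formylation through a dialkoxycarbenium ion); loss of ethanol and water gives 15. No hydride is involved.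

Step 9. The risk is self-condensation of the ortho-quinone methide, O-alkylation, or decay of the quinone methide partner under the amine that is released. The fallback sets out from 15 and 16 and returns at 18; it couples two aromatic partners and adjusts the oxidation level last. NaBH4 in MeOH at 0 °C would add hydride 1,6 to 15 to give (3R,4S)-3,4,5-trimethylisochromane-6,8-diol F7, a resorcinol with C7 as its only free position. Heating F7 with 16 (MeCN, 70 °C) would give the diarylmethane (3R,4S)-7-{[(3R,4S)-6,8-dihydroxy-3,4,5-trimethylisochroman-7-yl]methyl}-6,8-dihydroxy-3,4,5-trimethylisochroman-1-one F8. DDQ (1 equiv, CH2Cl2/dioxane) should abstract hydride from the cyclic benzylic ether CH2, the position stabilised by the ring oxygen and the para hydroxyl, to give 18.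

**Further compounds**

F1 | step 5 | N,N-diethyl-6-ethyl-2-hydroxy-4-methoxy-5-methyl-3-(trimethylsilyl)benzamide | CCN(CC)C(=O)c1c(O)c([Si](C)(C)C)c(OC)c(C)c1CC
F2 | step 5 | N,N-diethyl-6-ethyl-2,4-dimethoxy-5-methyl-3-(trimethylsilyl)benzamide | CCN(CC)C(=O)c1c(OC)c([Si](C)(C)C)c(OC)c(C)c1CC
F3 | step 5 | N,N-diethyl-2,4-dimethoxy-5-methyl-6-(3-oxobutan-2-yl)-3-(trimethylsilyl)benzamide (racemic) | CCN(CC)C(=O)c1c(OC)c([Si](C)(C)C)c(OC)c(C)c1C(C)C(C)=O
F4 | step 5 | N,N-diethyl-6-[(2S,3R)-3-hydroxybutan-2-yl]-2,4-dimethoxy-5-methyl-3-(trimethylsilyl)benzamide | CCN(CC)C(=O)c1c(OC)c([Si](C)(C)C)c(OC)c(C)c1[C@H](C)[C@@H](C)O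
F5 | step 5 | (3R,4S)-6,8-dimethoxy-3,4,5-trimethylisochroman-1-one | c1c(OC)c(C)c2c(c1OC)C(=O)O[C@H](C)[C@H]2C
F6 | step 7 | (2R,3S)-3-(3,5-dihydroxy-2-methylphenyl)butan-2-ol | Cc1c(O)cc(O)cc1[C@H](C)[C@@H](C)O
F7 | step 9 | (3R,4S)-3,4,5-trimethylisochromane-6,8-diol | c1c(O)c(C)c2c(c1O)CO[C@H](C)[C@H]2C
F8 | step 9 | (3R,4S)-7-{[(3R,4S)-6,8-dihydroxy-3,4,5-trimethylisochroman-7-yl]methyl}-6,8-dihydroxy-3,4,5-trimethylisochroman-1-one | C(c1c(O)c(C)c2c(c1O)CO[C@H](C)[C@H]2C)c1c(O)c(C)c2c(c1O)C(=O)O[C@H](C)[C@H]2C
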